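**Strategy**

Everything rests on cutting three consecutive bonds, C6–C5, C5–C4 and C4–C3, of the 2,8-dioxabicyclo[3.2.1]octane core. The feature exploited is that C3, C4 and C5 of the dioxane ring each carry one oxygen and one carboxyl carbon, so the triad is three glyoxylate units in a row, capped at C5 by C6 of the five-membered ring. One anionic cascade joins vinylmagnesium bromide, two molecules of a silyl glyoxylate and tert-butyl glyoxylate, making all three bonds and three stereocentres without closing a ring. Its precursors are therefore only a Grignard reagent and two achiral two-carbon esters; resolution, side-chain acylation, ketalisation and C3 equilibration complete the target.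

Key step: step 4

Remark on the chemistry: the aldol that ends the cascade is assumed to set C3 opposite to the target relative to C4 and C5. Compounds 9 to 22 are therefore drawn with C3 as R, and step 14 inverts it; if the aldol gives the target C3 configuration directly, step 14 falls away. Compound 9 is racemic, and its SMILES shows the enantiomer that is carried on.

**Route**

Step 1
Reactants: 1 tert-butyl diazoacetate
Product: 2 tert-butyl 2-(tert-butyldimethylsilyl)-2-diazoacetate
Conditions: TBSOTf, i-Pr2NEt, Et2O, −40 °C → rt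
Reagents that add atoms: tert-butyldimethylsilyl trifluoromethanesulfonate, CC(C)(C)[Si](C)(C)OS(=O)(=O)C(F)(F)F
Why: C-silylation of a diazo ester, in which the nucleophilic diazo carbon attacks the silyl triflate and the amine removes the proton of the diazonium intermediate.

Step 2
Reactants: 2 tert-butyl 2-(tert-butyldimethylsilyl)-2-diazoacetate
Product: 3 tert-butyl 2-(tert-butyldimethylsilyl)-2-oxoacetate (the silyl glyoxylate)
Conditions: KHSO5 (as Oxone), NaHCO3, acetone, CH2Cl2/H2O, 0 °C → rt
Reagents that add atoms: potassium peroxymonosulfate, [K+].[O-]S(=O)(=O)OO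
Why: diazo-to-carbonyl oxidation, in which dimethyldioxirane formed in the flask transfers oxygen to the diazo carbon with loss of N2.

Step 3
Reactants: 4 di-tert-butyl fumarate
Product: 5 tert-butyl glyoxylate (two molecules from each molecule of 4)
Conditions: O3, CH2Cl2, −78 °C; Me2S, −78 °C → rt; distilled from P2O5 just before use
Reagents that add atoms: ozone, [O-][O+]=O
Why: ozonolysis of a symmetrical alkene with reductive work-up, giving the anhydrous aldehyde after distillation.

Step 4
Reactants: 6 vinylmagnesium bromide; 3 tert-butyl 2-(tert-butyldimethylsilyl)-2-oxoacetate (two equivalents); 5 tert-butyl glyoxylate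
Product: 9 racemic tri-tert-butyl (1R*,2S*,3R*)-2,3-bis(tert-butyldimethylsilyloxy)-1-hydroxypent-4-ene-1,2,3-tricarboxylate, via magnesium dienolate 7 (not isolated), via magnesium enolate 8 (not isolated)
Conditions: 6 added to 3 (2 equiv), THF, −78 °C → −45 °C; then 5, −45 °C → rt; aq NH4Cl
Reagents that add atoms: none
Why: The Grignard reagent adds to the silyl ketone of the first molecule of 3 (C6–C5) and a 1,2-Brook shift of silicon from carbon to oxygen gives dienolate 7, which adds through its α-carbon to the ketone of the second molecule of 3 (C5–C4); a second Brook shift gives enolate 8, which is trapped by aldehyde 5 in an aldol addition (C4–C3), leaving the C3 alkoxide that becomes the free hydroxyl. The closest known reaction type is the nucleophile-triggered Brook rearrangement/aldol coupling of silyl glyoxylates, here run twice in a row before termination. No ring is closed. C5 is set when 7 adds to 3 through a closed, magnesium-chelated transition state, and C4 and C3 are set in the terminating aldol through a chair transition state with the glyoxylate bound to magnesium, which is expected to give the C3 epimer of the target triad; absolute configuration is not controlled, so 9 is racemic. The step needs chemoselectivity and control of chain length: the silyl ketone of 3 is far more electrophilic than its tert-butyl ester, the Brook shift outruns a second Grignard addition, the 2:1 ratio of 3 to 6 at low temperature limits the chain to two glycolate units before 5 is added, and the bulky silyl and tert-butyl groups disfavour γ-attack of the dienolate.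

Step 5
Reactants: 9 racemic tri-tert-butyl (1R*,2S*,3R*)-2,3-bis(tert-butyldimethylsilyloxy)-1-hydroxypent-4-ene-1,2,3-tricarboxylate
Product: 10 tri-tert-butyl (1R,2S,3R)-2,3-bis(tert-butyldimethylsilyloxy)-1-hydroxypent-4-ene-1,2,3-tricarboxylate (single enantiomer)
Conditions: PdCl2(nbd) (cat., nbd = norbornadiene), (−)-sparteine, O2 (1 atm), 3 Å MS, t-BuOH, 65 °C, stopped just past half conversion
Reagents that add atoms: none
Why: oxidative kinetic resolution of a secondary alcohol by a divalent palladium–sparteine catalyst, in which the mirror-image enantiomer should be oxidised at the C3 carbinol to the α-keto ester while the needed enantiomer remains and is separated by chromatography.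

Step 6
Reactants: 10 tri-tert-butyl (1R,2S,3R)-2,3-bis(tert-butyldimethylsilyloxy)-1-hydroxypent-4-ene-1,2,3-tricarboxylate
Product: 11 tri-tert-butyl (1R,2S,3R)-2,3-bis(tert-butyldimethylsilyloxy)-1-(triethylsilyloxy)pent-4-ene-1,2,3-tricarboxylate
Conditions: TESOTf, 2,6-lutidine, CH2Cl2, −78 °C → 0 °C
Reagents that add atoms: triethylsilyl trifluoromethanesulfonate, CC[Si](CC)(CC)OS(=O)(=O)C(F)(F)F
Why: silylation of a hindered secondary alcohol with a silyl triflate, which covers the C3 hydroxyl so that it neither consumes borane nor opens a retro-aldol path under the basic coupling of step 12.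

Step 7
Reactants: 12 (S)-2-methyl-3-phenylpropanoic acid
Product: 13 (S)-2-methyl-3-phenylpropan-1-ol
Conditions: LiAlH4, THF, 0 °C → rt
Reagents that add atoms: none
Why: hydride reduction of a carboxylic acid to the primary alcohol, which does not touch the α-stereocentre.

Step 8
Reactants: 13 (S)-2-methyl-3-phenylpropan-1-ol
Product: 14 (S)-2-methyl-3-phenylpropanal
Conditions: Dess–Martin periodinane, NaHCO3, CH2Cl2, 0 °C → rt; used crude at once
Reagents that add atoms: none
Why: Dess–Martin oxidation under buffered, base-free conditions, chosen so that the enolisable α-stereocentre is kept.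

Step 9
Reactants: 14 (S)-2-methyl-3-phenylpropanal
Product: 15 (4S)-2,4-dimethyl-5-phenylpent-1-en-3-ol (both C3 epimers)
Conditions: CH2=C(CH3)MgBr, THF, −78 °C; aq NH4Cl
Reagents that add atoms: isopropenylmagnesium bromide, CC(=C)[Mg]Br
Why: Grignard addition to an aldehyde, in which the new carbinol centre forms as a mixture that does not matter because step 10 removes it.

Step 10
Reactants: 15 (4S)-2,4-dimethyl-5-phenylpent-1-en-3-ol
Product: 17 ethyl (4E,6S)-4,6-dimethyl-7-phenylhept-4-enoate, via ketene acetal 16 (not isolated)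
Conditions: MeC(OEt)3, EtCO2H (cat.), 140 °C, EtOH distilled off
Reagents that add atoms: triethyl orthoacetate, CC(OCC)(OCC)OCC
Why: Johnson–Claisen rearrangement, in which a chair transition state with the CH(CH3)CH2Ph group equatorial should give the E trisubstituted alkene while the C6 stereocentre is not involved.

Step 11
Reactants: 17 ethyl (4E,6S)-4,6-dimethyl-7-phenylhept-4-enoate
Product: 18 S-(4-methylphenyl) (4E,6S)-4,6-dimethyl-7-phenylhept-4-enethioate
Conditions: AlMe3, 4-MeC6H4SH, CH2Cl2, 0 °C → rt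
Reagents that add atoms: 4-methylbenzenethiol, Cc1ccc(S)cc1
Why: ester-to-thioester exchange with a dimethylaluminium thiolate formed in the flask, a Lewis-acidic sulfur nucleophile that leaves the alkene and the stereocentre alone.

Step 12
Reactants: 11 tri-tert-butyl (1R,2S,3R)-2,3-bis(tert-butyldimethylsilyloxy)-1-(triethylsilyloxy)pent-4-ene-1,2,3-tricarboxylate; 18 S-(4-methylphenyl) (4E,6S)-4,6-dimethyl-7-phenylhept-4-enethioate
Product: 20 tri-tert-butyl (1R,2S,3R,9E,11S)-2,3-bis(tert-butyldimethylsilyloxy)-9,11-dimethyl-6-oxo-12-phenyl-1-(triethylsilyloxy)dodec-9-ene-1,2,3-tricarboxylate, via alkylborane 19 (not isolated)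
Conditions: 9-BBN dimer, THF, 0 °C → rt; then 18, Pd(PPh3)4 (cat.), Cu(O2C-2-thienyl), Cs2CO3, THF, 45 °C
Reagents that add atoms: none
Why: anti-Markovnikov hydroboration of the vinyl group followed by Liebeskind–Srogl ketone synthesis, in which zerovalent palladium inserts into the acyl–sulfur bond, the monovalent copper carboxylate takes up the thiolate, the base-activated B-alkyl group transfers the primary C7 carbon and reductive elimination forms the C7–C1 bond without touching a stereocentre.

Step 13
Reactants: 20 tri-tert-butyl (1R,2S,3R,9E,11S)-2,3-bis(tert-butyldimethylsilyloxy)-9,11-dimethyl-6-oxo-12-phenyl-1-(triethylsilyloxy)dodec-9-ene-1,2,3-tricarboxylate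
Product: 22 tri-tert-butyl (1S,3R,4S,5R)-1-[(3E,5S)-3,5-dimethyl-6-phenylhex-3-en-1-yl]-4-hydroxy-2,8-dioxabicyclo[3.2.1]octane-3,4,5-tricarboxylate, via keto triol 21 (not isolated)
Conditions: HF (48% aq), MeCN, 0 °C → rt; then CSA (cat.), 4 Å MS, CH2Cl2, rt
Reagents that add atoms: none
Why: fluoride-driven cleavage of the three silyl ethers in a weakly acidic medium that should spare tert-butyl esters, followed by thermodynamic intramolecular ketalisation in which the C5 hydroxyl closes the five-membered ring on the C1 ketone and the C3 hydroxyl closes the dioxane ring on the oxocarbenium ion, the C1 configuration being fixed by the bridged geometry.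

Step 14
Reactants: 22 tri-tert-butyl (1S,3R,4S,5R)-1-[(3E,5S)-3,5-dimethyl-6-phenylhex-3-en-1-yl]-4-hydroxy-2,8-dioxabicyclo[3.2.1]octane-3,4,5-tricarboxylate
Product: 23 tri-tert-butyl (1S,3S,4S,5R)-1-[(3E,5S)-3,5-dimethyl-6-phenylhex-3-en-1-yl]-4-hydroxy-2,8-dioxabicyclo[3.2.1]octane-3,4,5-tricarboxylate
Conditions: KOt-Bu, t-BuOH/THF, rt; AcOH quench; recovered 22 resubmitted
Reagents that add atoms: none
Why: base-mediated epimerisation through the ester enolate at C3, the only enolisable carbon of the core, which should equilibrate towards the C3 ester equatorial on the chair dioxane ring and away from the C6–C7 bridge, while tert-butoxide exchange at the esters is degenerate.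

Step 15
Reactants: 23 tri-tert-butyl (1S,3S,4S,5R)-1-[(3E,5S)-3,5-dimethyl-6-phenylhex-3-en-1-yl]-4-hydroxy-2,8-dioxabicyclo[3.2.1]octane-3,4,5-tricarboxylate
Product: 24 (1S,3S,4S,5R)-1-[(3E,5S)-3,5-dimethyl-6-phenylhex-3-en-1-yl]-4-hydroxy-2,8-dioxabicyclo[3.2.1]octane-3,4,5-tricarboxylic acid (CNP0217737.2)
Conditions: TFA, CH2Cl2, rt
Reagents that add atoms: none
Why: acidolysis of the three tert-butyl esters with loss of 2-methylpropene, under anhydrous acid to which the bicyclic ketal should be stable.

**Compound list**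

1 | tert-butyl diazoacetate | [N-]=[N+]=CC(=O)OC(C)(C)C | starting material
2 | tert-butyl 2-(tert-butyldimethylsilyl)-2-diazoacetate | [N-]=[N+]=C(C(=O)OC(C)(C)C)[Si](C)(C)C(C)(C)C | intermediate
3 | tert-butyl 2-(tert-butyldimethylsilyl)-2-oxoacetate | CC(C)(C)OC(=O)C(=O)[Si](C)(C)C(C)(C)C | intermediate
4 | di-tert-butyl fumarate | CC(C)(C)OC(=O)/C=C/C(=O)OC(C)(C)C | starting material
5 | tert-butyl glyoxylate | O=CC(=O)OC(C)(C)C | intermediate
6 | vinylmagnesium bromide | C=C[Mg]Br | starting material
7 | bromomagnesium dienolate of tert-butyl 2-(tert-butyldimethylsilyloxy)but-3-enoate (not isolated) | C=CC(O[Si](C)(C)C(C)(C)C)=C(OC(C)(C)C)O[Mg]Br | intermediate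
8 | bromomagnesium enolate formed after the second addition and Brook shift, racemic at C5 (not isolated) | C=CC(O[Si](C)(C)C(C)(C)C)(C(=O)OC(C)(C)C)C(O[Si](C)(C)C(C)(C)C)=C(OC(C)(C)C)O[Mg]Br | intermediate
9 | racemic tri-tert-butyl (1R*,2S*,3R*)-2,3-bis(tert-butyldimethylsilyloxy)-1-hydroxypent-4-ene-1,2,3-tricarboxylate; chain C1, C2, C3 are core C3, C4, C5; needed enantiomer drawn | C=C[C@](O[Si](C)(C)C(C)(C)C)(C(=O)OC(C)(C)C)[C@](O[Si](C)(C)C(C)(C)C)(C(=O)OC(C)(C)C)[C@@H](O)C(=O)OC(C)(C)C | intermediate
10 | tri-tert-butyl (1R,2S,3R)-2,3-bis(tert-butyldimethylsilyloxy)-1-hydroxypent-4-ene-1,2,3-tricarboxylate, single enantiomer | C=C[C@](O[Si](C)(C)C(C)(C)C)(C(=O)OC(C)(C)C)[C@](O[Si](C)(C)C(C)(C)C)(C(=O)OC(C)(C)C)[C@@H](O)C(=O)OC(C)(C)C | intermediate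
11 | tri-tert-butyl (1R,2S,3R)-2,3-bis(tert-butyldimethylsilyloxy)-1-(triethylsilyloxy)pent-4-ene-1,2,3-tricarboxylate | C=C[C@](O[Si](C)(C)C(C)(C)C)(C(=O)OC(C)(C)C)[C@](O[Si](C)(C)C(C)(C)C)(C(=O)OC(C)(C)C)[C@@H](O[Si](CC)(CC)CC)C(=O)OC(C)(C)C | intermediate
12 | (S)-2-methyl-3-phenylpropanoic acid | OC(=O)[C@@H](C)Cc1ccccc1 | starting material
13 | (S)-2-methyl-3-phenylpropan-1-ol | OC[C@@H](C)Cc1ccccc1 | intermediate
14 | (S)-2-methyl-3-phenylpropanal | O=C[C@@H](C)Cc1ccccc1 | intermediate
15 | (4S)-2,4-dimethyl-5-phenylpent-1-en-3-ol, both C3 epimers | CC(=C)C(O)[C@@H](C)Cc1ccccc1 | intermediate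
16 | mixed ketene acetal, 1-ethoxyvinyl ether of 15 (not isolated) | C=C(OCC)OC(C(C)=C)[C@@H](C)Cc1ccccc1 | intermediate
17 | ethyl (4E,6S)-4,6-dimethyl-7-phenylhept-4-enoate | C/C(=C\[C@@H](C)Cc1ccccc1)CCC(=O)OCC | intermediate
18 | S-(4-methylphenyl) (4E,6S)-4,6-dimethyl-7-phenylhept-4-enethioate | C/C(=C\[C@@H](C)Cc1ccccc1)CCC(=O)Sc1ccc(C)cc1 | intermediate
19 | B-alkyl-9-borabicyclo[3.3.1]nonane from 11, boron on C7 (not isolated) | C(C[C@](O[Si](C)(C)C(C)(C)C)(C(=O)OC(C)(C)C)[C@](O[Si](C)(C)C(C)(C)C)(C(=O)OC(C)(C)C)[C@@H](O[Si](CC)(CC)CC)C(=O)OC(C)(C)C)B1C2CCCC1CCC2 | intermediate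
20 | tri-tert-butyl (1R,2S,3R,9E,11S)-2,3-bis(tert-butyldimethylsilyloxy)-9,11-dimethyl-6-oxo-12-phenyl-1-(triethylsilyloxy)dodec-9-ene-1,2,3-tricarboxylate (C1 ketone) | C/C(=C\[C@@H](C)Cc1ccccc1)CCC(=O)CC[C@](O[Si](C)(C)C(C)(C)C)(C(=O)OC(C)(C)C)[C@](O[Si](C)(C)C(C)(C)C)(C(=O)OC(C)(C)C)[C@@H](O[Si](CC)(CC)CC)C(=O)OC(C)(C)C | intermediate
21 | tri-tert-butyl (1R,2S,3R,9E,11S)-1,2,3-trihydroxy-9,11-dimethyl-6-oxo-12-phenyldodec-9-ene-1,2,3-tricarboxylate (not isolated) | C/C(=C\[C@@H](C)Cc1ccccc1)CCC(=O)CC[C@](O)(C(=O)OC(C)(C)C)[C@](O)(C(=O)OC(C)(C)C)[C@@H](O)C(=O)OC(C)(C)C | intermediate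
22 | tri-tert-butyl (1S,3R,4S,5R)-1-[(3E,5S)-3,5-dimethyl-6-phenylhex-3-en-1-yl]-4-hydroxy-2,8-dioxabicyclo[3.2.1]octane-3,4,5-tricarboxylate (C3 epimer) | C/C(=C\[C@@H](C)Cc1ccccc1)CC[C@@]12CC[C@@](C(=O)OC(C)(C)C)(O1)[C@](O)(C(=O)OC(C)(C)C)[C@H](C(=O)OC(C)(C)C)O2 | intermediate
23 | tri-tert-butyl (1S,3S,4S,5R)-1-[(3E,5S)-3,5-dimethyl-6-phenylhex-3-en-1-yl]-4-hydroxy-2,8-dioxabicyclo[3.2.1]octane-3,4,5-tricarboxylate | C/C(=C\[C@@H](C)Cc1ccccc1)CC[C@@]12CC[C@@](C(=O)OC(C)(C)C)(O1)[C@](O)(C(=O)OC(C)(C)C)[C@@H](C(=O)OC(C)(C)C)O2 | intermediate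
24 | (1S,3S,4S,5R)-1-[(3E,5S)-3,5-dimethyl-6-phenylhex-3-en-1-yl]-4-hydroxy-2,8-dioxabicyclo[3.2.1]octane-3,4,5-tricarboxylic acid | C/C(=C\[C@@H](C)Cc1ccccc1)CC[C@@]12CC[C@@](C(=O)O)(O1)[C@](O)(C(=O)O)[C@@H](C(=O)O)O2 | target

**Step count**

Total steps: 15. Longest linear sequence: 9 steps (steps 1, 2, 4, 5, 6, 12, 13, 14, 15; the side-chain branch, steps 7 to 11 and then 12 to 15, is equally long).

**Steps most likely to fail**

Step 4. The chain may lose count: the first enolate may be protonated or add in the wrong number of glyoxylate units, or the dienolate may react at its γ-carbon, and the closed aldol transition state may give poor diastereocontrol. The fallback sets out from 5 and 6 and comes back at 9. Vinylmagnesium bromide is added to tert-butyl glyoxylate at −78 °C to give racemic tert-butyl 2-hydroxybut-3-enoate F1, which is silylated (TBSCl, imidazole, DMF) to tert-butyl 2-(tert-butyldimethylsilyloxy)but-3-enoate F2. Deprotonation with LiN(i-Pr)2 in THF at −78 °C gives the lithium dienolate F3 in a defined amount; MgBr2·OEt2 may be added to restore the magnesium counter-ion. One equivalent of 3 is then added; addition and Brook shift give the lithium enolate F4, which is trapped with 5 to return to 9. The first enolate is thus made by deprotonation and not by Grignard addition, so each glyoxylate unit is introduced in a separate, stoichiometric operation.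

Step 12. Transfer of the alkyl group from boron may be slow next to the fully substituted C5, so that the acylpalladium species decarbonylates or the borane is protonated before coupling. The fallback sets out from 11 and comes back at 20. Hydroboration with 9-BBN followed by oxidation (NaBO3·4H2O, THF/H2O) gives the primary C7 alcohol F5, which is converted at once (I2, PPh3, imidazole, CH2Cl2) into the primary iodide F6. Zinc insertion (activated Zn, THF/DMA) gives the alkylzinc iodide F7. This is coupled with thioester 18 under Fukuyama conditions (PdCl2(PPh3)2 cat., THF/toluene, rt) to return to ketone 20.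

Step 13. Cleavage of the two neighbouring tertiary silyl ethers may stall, tert-butyl esters may be lost or lactonise under the acid, or the keto triol may close to another ketal. The fallback sets out from 20 and comes back at 22. Treatment with TFA/H2O in CH2Cl2 at rt removes all silyl groups and all tert-butyl esters and equilibrates the ketal, giving (1S,3R,4S,5R)-1-[(3E,5S)-3,5-dimethyl-6-phenylhex-3-en-1-yl]-4-hydroxy-2,8-dioxabicyclo[3.2.1]octane-3,4,5-tricarboxylic acid F8. This is re-esterified with N,N'-diisopropyl-O-tert-butylisourea in CH2Cl2 to return to 22.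

**Further compounds**

F1 | step 4 | tert-butyl 2-hydroxybut-3-enoate (racemic) | C=CC(O)C(=O)OC(C)(C)C
F2 | step 4 | tert-butyl 2-(tert-butyldimethylsilyloxy)but-3-enoate (racemic) | C=CC(O[Si](C)(C)C(C)(C)C)C(=O)OC(C)(C)C
F3 | step 4 | lithium dienolate of F2 | C=CC(O[Si](C)(C)C(C)(C)C)=C(OC(C)(C)C)O[Li]
F4 | step 4 | lithium enolate formed after addition to 3 and Brook shift | C=CC(O[Si](C)(C)C(C)(C)C)(C(=O)OC(C)(C)C)C(O[Si](C)(C)C(C)(C)C)=C(OC(C)(C)C)O[Li]
F5 | step 12 | tri-tert-butyl (1R,2S,3R)-2,3-bis(tert-butyldimethylsilyloxy)-5-hydroxy-1-(triethylsilyloxy)pentane-1,2,3-tricarboxylate | OCC[C@](O[Si](C)(C)C(C)(C)C)(C(=O)OC(C)(C)C)[C@](O[Si](C)(C)C(C)(C)C)(C(=O)OC(C)(C)C)[C@@H](O[Si](CC)(CC)CC)C(=O)OC(C)(C)C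
F6 | step 12 | tri-tert-butyl (1R,2S,3R)-2,3-bis(tert-butyldimethylsilyloxy)-5-iodo-1-(triethylsilyloxy)pentane-1,2,3-tricarboxylate | ICC[C@](O[Si](C)(C)C(C)(C)C)(C(=O)OC(C)(C)C)[C@](O[Si](C)(C)C(C)(C)C)(C(=O)OC(C)(C)C)[C@@H](O[Si](CC)(CC)CC)C(=O)OC(C)(C)C
F7 | step 12 | alkylzinc iodide from F6 | I[Zn]CC[C@](O[Si](C)(C)C(C)(C)C)(C(=O)OC(C)(C)C)[C@](O[Si](C)(C)C(C)(C)C)(C(=O)OC(C)(C)C)[C@@H](O[Si](CC)(CC)CC)C(=O)OC(C)(C)C
F8 | step 13 | (1S,3R,4S,5R)-1-[(3E,5S)-3,5-dimethyl-6-phenylhex-3-en-1-yl]-4-hydroxy-2,8-dioxabicyclo[3.2.1]octane-3,4,5-tricarboxylic acid | C/C(=C\[C@@H](C)Cc1ccccc1)CC[C@@]12CC[C@@](C(=O)O)(O1)[C@](O)(C(=O)O)[C@H](C(=O)O)O2
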